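The target is an achiral, mirror-symmetric trimer: a central butanoylphloroglucinol ring whose C3 and C5 each carry a CH2 bridge to an aspidinol ring. Each bridge is cut between the CH2 and the central-ring carbon. The key step exploits the free OH ortho to each bridge CH2 on the outer rings and the two equivalent OH-flanked CH carbons (C3, C5) of the central ring: an aspidinol ortho-quinone methide, released from a benzylic Mannich base as in the presumed biogenesis, C-benzylates butanoylphloroglucinol twice in one flask, the second addition (onto the mono-benzylated intermediate) completing the skeleton. The precursors are thus aminomethyl-aspidinol and the bare core.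

Key step: step 4

Remark: the target has no stereocentre or other stereogenic element, so the single species drawn is obtained without stereocontrol and the SMILES carry no stereodescriptors.
Remark: 2,4,6-trihydroxytoluene (1) and 1-(2,4,6-trihydroxyphenyl)butan-1-one (5) are taken as catalogue chemicals.

Step 1
Reactants: 1 2,4,6-trihydroxytoluene (2-methylbenzene-1,3,5-triol)
Product: 2 1-(2,4,6-trihydroxy-3-methylphenyl)butan-1-one
Conditions: PrCOCl (1.05 equiv), AlCl3 (3.5 equiv), CH2Cl2–MeNO2, 0 °C → 40 °C; ice/aq. HCl
Reagents that add atoms: butanoyl chloride CCCC(=O)Cl
Why: Friedel–Crafts C-acylation of an electron-rich phloroglucinol; the two free ring carbons of 1 are equivalent and the first acyl group deactivates the ring towards a second acylation, so a single regioisomer is expected.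

Step 2
Reactants: 2 1-(2,4,6-trihydroxy-3-methylphenyl)butan-1-one
Product: 3 aspidinol [1-(2,6-dihydroxy-4-methoxy-3-methylphenyl)butan-1-one]
Conditions: Me2SO4 (1.0 equiv), K2CO3 (1.0 equiv), acetone, rt → 45 °C
Reagents that add atoms: dimethyl sulfate COS(=O)(=O)OC
Why: Williamson O-methylation with limiting base and electrophile; the 4-OH para to the ketone is the most acidic hydroxyl and is not held in the hydrogen-bonded chelate with the C=O that tempers the 2- and 6-OH groups, so monomethylation should occur mainly there (the usual selectivity of 2,4,6-trihydroxyaryl ketones).

Step 3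
Reactants: 3 aspidinol
Product: 4 1-[3-[(dimethylamino)methyl]-2,6-dihydroxy-4-methoxy-5-methylphenyl]butan-1-one
Conditions: Me2NCH2NMe2 (1.1 equiv), THF, 0 °C → rt; concentrate below 30 °C, use directly
Reagents that add atoms: bis(dimethylamino)methane CN(C)CN(C)C
Why: Mannich aminomethylation of a phenol with an aminal; the acidic phenol protonates the aminal to release CH2=NMe2+, which attacks the only unsubstituted ring carbon of 3, so the site is unambiguous, and the absence of free formaldehyde should suppress methylene-bis-aspidinol formation.

Step 4
Reactants: 4 1-[3-[(dimethylamino)methyl]-2,6-dihydroxy-4-methoxy-5-methylphenyl]butan-1-one (2.2 equiv); 5 1-(2,4,6-trihydroxyphenyl)butan-1-one (1.0 equiv)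
Product: 8 1-[3,5-bis[(3-butanoyl-2,4-dihydroxy-6-methoxy-5-methylphenyl)methyl]-2,4,6-trihydroxyphenyl]butan-1-one, via aspidinol ortho-quinone methide 6 (not isolated), via mono-benzylated butanoylphloroglucinol 7 (not isolated)
Conditions: 1,4-dioxane, 90 °C, slow addition of 4 to 5, Ar sparge (removes Me2NH); dilute aq. HCl work-up
Reagents that add atoms: none
Why: The Mannich base 4, in which the acidic C2–OH ortho to the CH2NMe2 group protonates the amine, should lose dimethylamine on warming to give ortho-quinone methide 6, whose exocyclic CH2 is attacked by the ammonium phenolate of 5 at C3, the free ring carbon flanked by two OH groups; tautomerisation restores the aromatic ring to give 7, and the same sequence at the remaining free carbon C5 of the central ring forms the second, symmetry-equivalent CH2–aryl bond of 8, joining the aspidinol-CH2 unit to the already mono-benzylated core. The closest known reaction type is the thermal ortho-quinone methide Michael/Friedel–Crafts benzylation of phloroglucinols by phenolic Mannich bases, the laboratory counterpart of the biogenetic methylene bridging of acylphloroglucinols. No ring is closed and no stereocentre is formed. The step needs cross- over self-coupling, C- over O-alkylation and complete double alkylation: 4 has no free ring carbon and can only attack itself at an ipso position, 5 offers exactly two equivalent unsubstituted nucleophilic carbons so regiochemistry is fixed, O-benzylation is reversible whereas C-benzylation is driven by rearomatisation, and 7 retains a phloroglucinol-type free carbon as nucleophilic as those of 5, so a slight excess of slowly added 4 should carry the reaction through to 8. Sweeping out Me2NH limits base-induced retro-Michael scrambling of the diarylmethane bonds.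

Compound list
1 | 2,4,6-trihydroxytoluene (2-methylbenzene-1,3,5-triol) | Cc1c(O)cc(O)cc1O | starting material
2 | 1-(2,4,6-trihydroxy-3-methylphenyl)butan-1-one | CCCC(=O)c1c(O)cc(O)c(C)c1O | intermediate
3 | aspidinol, 1-(2,6-dihydroxy-4-methoxy-3-methylphenyl)butan-1-one | CCCC(=O)c1c(O)cc(OC)c(C)c1O | intermediate
4 | 1-[3-[(dimethylamino)methyl]-2,6-dihydroxy-4-methoxy-5-methylphenyl]butan-1-one | CCCC(=O)c1c(O)c(C)c(OC)c(CN(C)C)c1O | intermediate
5 | 1-(2,4,6-trihydroxyphenyl)butan-1-one | CCCC(=O)c1c(O)cc(O)cc1O | starting material
6 | 2-butanoyl-3-hydroxy-5-methoxy-4-methyl-6-methylidenecyclohexa-2,4-dien-1-one (aspidinol ortho-quinone methide) | CCCC(=O)C1=C(O)C(C)=C(OC)C(=C)C1=O | intermediate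
7 | 1-[3-[(3-butanoyl-2,4-dihydroxy-6-methoxy-5-methylphenyl)methyl]-2,4,6-trihydroxyphenyl]butan-1-one | CCCC(=O)c1c(O)cc(O)c(Cc2c(O)c(C(=O)CCC)c(O)c(C)c2OC)c1O | intermediate
8 | 1-[3,5-bis[(3-butanoyl-2,4-dihydroxy-6-methoxy-5-methylphenyl)methyl]-2,4,6-trihydroxyphenyl]butan-1-one (CNP0264591.0) | CCCC(=O)c1c(O)c(Cc2c(O)c(C(=O)CCC)c(O)c(C)c2OC)c(O)c(Cc2c(O)c(C(=O)CCC)c(O)c(C)c2OC)c1O | target

Total step count: 4. Longest linear sequence: 4 steps (1 → 2 → 3 → 4 → 8).

Steps most likely to fail

Step 4. The quinone methide may be consumed by ipso attack of a second aspidinol unit with loss of the aminomethyl carbon (self-coupling), the liberated amine may promote retro-Michael exchange of the new diarylmethane bonds, or the reaction may stall after the first benzylation. The fallback forms the same CH2–aryl bonds by reductive alkylation instead of quinone methide transfer. It sets out from 3: Vilsmeier–Haack formylation (POCl3, DMF, then aq. NaOAc) at the only free ring carbon should give 3-butanoyl-2,4-dihydroxy-6-methoxy-5-methylbenzaldehyde F1. F1 (2.2 equiv) is then condensed with 5 in the presence of catalytic L-proline and Hantzsch ester (three-component reductive alkylation: Knoevenagel-type condensation at C3 and C5 of the central ring, then transfer hydrogenation of the conjugated methide). This passes through 7 and comes back to the route at 8. No amine leaving group and no free aspidinol quinone methide are involved, which removes the self-coupling and scrambling pathways.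

Step 3. The Mannich base may lose dimethylamine during concentration and self-condense by ipso substitution before the nucleophile is present. The fallback replaces the amine by a sulfinate leaving group, giving a bench-stable, non-basic quinone methide precursor. It sets out from 3: three-component condensation with paraformaldehyde and sodium p-toluenesulfinate in aqueous formic acid should give 1-[2,6-dihydroxy-4-methoxy-3-methyl-5-[(4-methylbenzenesulfonyl)methyl]phenyl]butan-1-one F2. Treated with NaHCO3 or K2CO3 in the presence of 5, F2 eliminates sulfinate to the quinone methide, coming back to the route at 6 (then 7 and 8 as in step 4).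

Step 2. Methylation may occur at one of the hydroxyls ortho to the ketone, or twice, giving regioisomeric and dimethyl ethers that are hard to separate. The fallback lets chelation rather than acidity choose the oxygen atoms. It sets out from 1: exhaustive O-methylation (Me2SO4, K2CO3, acetone, reflux) should give 1,3,5-trimethoxy-2-methylbenzene F3, which is also a catalogue compound. Friedel–Crafts butanoylation (PrCOCl, AlCl3, CH2Cl2, 0 °C) at one of its two equivalent free carbons gives 1-(2,4,6-trimethoxy-3-methylphenyl)butan-1-one F4. Excess BCl3 (CH2Cl2, 0 °C → rt) or AlCl3 in hot chlorobenzene then cleaves only the two methoxy groups ortho to the carbonyl by chelation-assisted demethylation, leaving the para methoxy group and coming back to the route at 3.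

Further compounds
F1 | step 4 | 3-butanoyl-2,4-dihydroxy-6-methoxy-5-methylbenzaldehyde | CCCC(=O)c1c(O)c(C)c(OC)c(C=O)c1O
F2 | step 3 | 1-[2,6-dihydroxy-4-methoxy-3-methyl-5-[(4-methylbenzenesulfonyl)methyl]phenyl]butan-1-one | CCCC(=O)c1c(O)c(C)c(OC)c(CS(=O)(=O)c2ccc(C)cc2)c1O
F3 | step 2 | 1,3,5-trimethoxy-2-methylbenzene | COc1cc(OC)c(C)c(OC)c1
F4 | step 2 | 1-(2,4,6-trimethoxy-3-methylphenyl)butan-1-one | CCCC(=O)c1c(OC)cc(OC)c(C)c1OC
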